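**Two slices.** Per percent of homo product, the midnight run gains less target up to 10.0 min than after it: the first slice brings 11.6% of target against 58.3% of homo product, and the slice from there to 50.0 min brings 5.8 percentage points against 10 points.

**The flasks.** With reagent, substrate goes to target when partner takes part and to homo product when a second substrate does. The four new flasks differ in feed and warming.

| flask | substrate | partner | reagent | capture agent | temperature | remark | time |
|---|---|---|---|---|---|---|---|
| midnight | 13 mM | 1.1 equiv | 1.1 equiv | 1.3 mM | 100 °C | run made earlier |  |
| autumn | 13 mM | 1.1 equiv | 0.55 equiv | 1.3 mM | 100 °C | run made earlier |  |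
| Monday's | 13 mM | 1.10 equiv | 1.10 equiv | 1.30 mM |  | everything together at the start at 70 °C, warmed to 100 °C at 15 min | 80 min |
| Wednesday's | 13 mM | 1.10 equiv | 1.10 equiv (fed, over 15 min) | 1.30 mM | 100 °C | all else is in the flask from the start; the feed brings no volume worth counting | 80 min |
| Tuesday's | 13 mM | 1.10 equiv | 1.10 equiv | 1.30 mM | 100 °C | everything together at the start | 80 min |
| Saturday's | 13 mM (fed, over 15 min) | 1.10 equiv | 1.10 equiv | 1.30 mM |  | the addition at 70 °C, then warmed to 100 °C; the feed brings no volume worth counting | 80 min |

- midnight (time / min: target / %, homo product / %): 10.0: 11.6, 58.3; 20.0: 15.4, 65.5; 30.0: 17.4, 67.3; 40.0: 17.2, 67.4; 50.0: 17.4, 68.4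
- autumn (time / min: target / %, homo product / %): 0.667: 0.1, 1.3; 1.33: 0.6, 3.0; 2.50: 1.9, 9.5; 4.00: 2.8, 18.7; 8.00: 4.6, 29.2

(readings scatter by 0.5 percentage points)

- the flask with the highest share of target in target plus homo product ("all alike" if they lie within 1.5 percentage points) (Monday's / Wednesday's / Tuesday's / Saturday's / all alike)
- share of target in target plus homo product at the end, Monday's
- share of target in target plus homo product at the end, Wednesday's
- share of target in target plus homo product at the end, Tuesday's
- share of target in target plus homo product at the end, Saturday's

- percentages count the substrate that a species holds: one homo product counts as two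
- the earlier runs do not show what temperature does; that part of a forecast is a guess

**Late share.** Dividing one gain by the other removes time. The late share, the part of target in what the flask adds after the first reading (a differential selectivity), is Δ[target]/(Δ[target]+Δ[homo product]) = 36.5%. The first slice gives 16.6%, and the midnight run up to 50.0 min gives 20.3%.

**First doubt.** Those late gains are small beside a scatter of 0.5 points per reading. But the slice from 10.0 min to 20.0 min by itself gives 34.5%, so the rise stands.

**Second doubt.** A lower pace might be what lifts the share. The autumn run, with 0.55 equiv of reagent, gains homo product at 0.626 of midnight's early pace, yet its share at 8.00 min is 13.6%. Its products hold 33.8% of the substrate there, whereas midnight's late slice starts from 69.9%. But midnight's late slice gains homo product at 0.0429 of that early pace, and it differs from the autumn run in reagent and in elapsed time as well, so low pace and low [substrate] both stay open as readings of the rise.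

**My reckoning.** Tuesday's repeats 20.3%, and Wednesday's, with reagent fed, stays near it. Saturday's feed is meant to hold [substrate] low, which is one of those two open readings, so my guess, and no more than that, puts Saturday's between 20.3% and 36.5%. The objection stands: at 70 °C substrate may pile up, and the earlier runs show nothing of temperature, so Monday's and the place within that range are guesses.

**The forecast.** It names Saturday's, with Monday's 20.5%, Wednesday's 20.5%, Tuesday's 20.3% and Saturday's 25%, on this ground: “Only feeding substrate keeps its concentration low, so Saturday should gain.” Its Saturday's figure is a point inside my range.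

**The result.** Saturday's leads: Monday's 25.5%, Wednesday's 21.6%, Tuesday's 21.7%, Saturday's 31.6%.

    open intermediate + capture agent → trapped intermediate (k = 1.42 M⁻¹ min⁻¹, Ea = 67.0 kJ mol⁻¹)
    target → over-reaction product (k = 2.05 × 10⁻⁴ min⁻¹, Ea = 130 kJ mol⁻¹)
    reagent + partner → second intermediate (k = 4.04 M⁻¹ min⁻¹, Ea = 53.0 kJ mol⁻¹)
    substrate + reagent → open intermediate (k = 38.7 M⁻¹ min⁻¹, Ea = 69.0 kJ mol⁻¹)
    open intermediate + second intermediate → target (k = 76.2 M⁻¹ min⁻¹, Ea = 39.0 kJ mol⁻¹)
    2 open intermediate → homo product (k = 48.8 M⁻¹ min⁻¹, Ea = 68.0 kJ mol⁻¹)
    (constants at 100 °C)

**Late share again.** Saturday's still holds 18.0% of its substrate at 80.0 min, with reagent at 0%. Its share stands 4.9 points under the late share. Wednesday's flask with 1.90 equiv of reagent ends at 27.9%, which is 8.6 points under the late share, with 0% of its substrate left.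

The readings come from a simulation with constants of no real substance, and the scatter is random.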